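**Remarks on the chemistry.** Ring positions are written with a hyphen (A-1 to A-6, B-1 to B-6, C-1 to C-6); labels without a hyphen (A1, A2 …, F1, F2 …) are compounds. The carbene complex and its benzannulation product map atom for atom onto rings A and B of the target, so no structure needed correcting. Two design changes are made to the precursor: the B-5 formyl group is carried as a 1,3-dioxolane rather than an acyclic acetal (more robust to chromatography and to the oxonium salt), and the lactone is activated as its enol diphenyl phosphate rather than a more labile sulfonate. All nine alkyl ethers (eight methyl, one ethyl) are assumed to be cleaved in one final operation.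

## Structural features

Phlorofucofuroeckol A is an achiral, fully aromatic nona-phenol. Rings A and B form a dibenzo-1,4-dioxin (A-6–O–B-1 and A-5–O–B-6). Ring B is also half of a dibenzofuran with ring C (bond B-5–C-6 and oxygen bridge B-4–O–C-1). Two 3,5-dihydroxyphenyl ethers hang on the A-1 oxygen (ring E) and the C-2 oxygen (ring F). There is no stereocentre and no stereogenic axis, so the whole problem is regiochemical: each ring is a phloroglucinol or 1,2,3,5-tetraoxygenated unit whose similar oxygens must be told apart. The free polyphenol is sensitive to oxidation and base, whereas the aryl–O–aryl bonds are robust, so the hydroxyls are kept as alkyl ethers until the last step. The real difficulties are three: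

- ring A carries four oxygens of three kinds and must be oriented correctly on ring B;
- the two diaryl ether oxygens on A-1 and C-2 are each flanked by two ortho oxygens;
- the furan must close between B-4 and C-1 and nowhere else.

The key step exploits the para pair of oxygens on A-1 and A-4, which flank the dioxin carbons A-6 and A-5. This is a hydroquinone mono-ether pattern, exactly what a carbene benzannulation delivers: carbene carbon to A-4 (OMe), carbon monoxide to A-1 (free OH), alkyne to A-3 and A-2 (OEt), and the dioxin C=C to A-5 and A-6.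

## Logic of the disconnections

**33 to 32.** The nine O–alkyl bonds are cut. The polyphenol is the fragile form, so it is unveiled last; 32 is neutral and can be purified. The forward step needs one reagent that cleaves eight methyl ethers and one ethyl ether without touching diaryl ether, dioxin or furan C–O bonds.

**32 to 31.** The furan bond O–B-4 is cut, leaving a hydroxyl on C-1 and hydrogen on B-4. B-4 is the only C–H ortho to the biaryl bond on ring B, because B-6 is oxygenated, so a phenol-directed C–H oxygenation has only one possible site and B-4 needs no prior functionalisation. The demand is an oxidative palladium catalysis that tolerates very electron-rich rings, and a C-1 hydroxyl that is the only free one.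

**31 to 21 and 29 (through 30).** The biaryl bond B-5–C-6 is cut. This is the most convergent cut and gives two halves of similar size. The forward coupling must form a tri-ortho-substituted biaryl from a 2,6-dialkoxyaryl boron reagent, and the C-1 oxygen must carry a group different from the methyl ethers.

**29 back to 22 (through 27, 26, 24, 23) with 16.** The C-6–B bond, the C-2–O–aryl bond, the C-2 oxygen (traced to a formyl carbon), the C-1 protecting group and the C-6 bromine are removed in turn. 22 already has the C-1 hydroxyl distinguished from the C-3 and C-5 methyl ethers and a carbon where the C-2 oxygen is needed. The demands are bromination ortho to the chelated hydroxyl, and an ether coupling that spares the C–Br bond.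

**21 to 18 (through 20).** The sulfonyl–oxygen bond is cut and the B-5 oxygen is traced to a formyl carbon. The formyl group is the handle that controls the very first step. The forward oxidation must take the aldehyde and leave the electron-rich arenes alone.

**18 to 15 and 16 (through 17).** The A-1–O–aryl bond to ring E is cut. 15 has a single free hydroxyl, on A-1, so no selectivity question arises. The demand is arylation of a phenol flanked by two oxygens.

**15 to 12 and 13.** The bonds A-4–A-3, A-2–A-1 and A-1–A-6 are cut. Ring A disappears, and its three non-dioxin oxygens come differentiated as methyl ether, ethyl ether and free hydroxyl. The forward step needs regioselective alkyne insertion and carbon monoxide insertion.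

**12 to 8 and 9.** The bond between the carbene carbon and the dioxin carbon is cut; metal, carbene carbon and its oxygen come from 9. The demand is a nucleophilic alkenyl metal located only on the dioxin carbon attached to the B-6 oxygen.

**8 to 6 (through 7).** The C–Sn and then the enol C–O(P) bond are cut, which reveals a lactone. The carbonyl carbon of 6 defines where the metal, and later ring A, will sit.

**6 to 1 and 2 (through 5 and 4).** The acetal, the acyl–oxygen bond to the B-6 oxygen and the CH2–O bond to the B-1 oxygen are cut. The two catechol oxygens of 1 are told apart by alkylating one and acylating the other, which fixes the orientation of the future dioxin.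

## Other disconnections considered

**Alternative 1:** chloroquinone hub.

- **Cut:** the aryl–oxygen bonds at A-1 (to ring E) and A-6 (to the B-1 oxygen). Ring A becomes 2,3-dichloro-5-methoxy-1,4-benzoquinone A2; rings B, C and F arrive as the dibenzofuran bromophenol A3.
- **Forward key step:** in one flask the phenoxide of 3,5-dimethoxyphenol A4 and then that of A3 replace the two chlorides of A2 by addition–elimination, giving the bis(aryloxy)quinone A1. No ring closes; the dioxin would follow by reduction and copper-mediated etherification onto the B-6 bromide.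
- **In favour:** three large pieces are joined without a transition metal. The congested A-1 ether forms by vinylogous acyl substitution, which should be less sensitive to flanking groups than a copper coupling. Ring A needs no construction.
- **Against:** the site and order of the two substitutions rest only on the modest bias that the remote methoxy group puts on the two C–Cl carbons. An aryloxy group on a quinone is itself a leaving group, so the slow second substitution by the hindered phenoxide of A3 could exchange the first aryloxy group or add at the free CH. Electron-rich phenoxides can reduce the quinone. A3 is a late, heavily substituted intermediate with a long synthesis of its own.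
- **Comparison:**
  - Structure: the chosen plan fixes the dioxin orientation by a covalent lactone before ring A exists; the alternative relies on kinetic order, which is the weaker control.
  - Mechanism: the alternative is simple polar chemistry and avoids stoichiometric chromium, a real advantage in handling.
  - Step economy: the alternative is the better plan in convergence, and probably about equal in total steps once the route to A3 is counted.

**Alternative 2:** two-directional benzannulation of rings E and F.

- **Cut:** the three C–C bonds in each of rings E and F that a cyclobutenone–ynol ether benzannulation forms. The outer rings are grown last on the bis(ethynyl ether) A6 of the pentacyclic core.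
- **Forward key step:** A6 is heated with two equivalents of 3-ethoxycyclobut-2-en-1-one A7. Each vinylketene from ring opening of A7 adds to an alkynyl ether; ring opening, six-electron closure and tautomerisation give the two 3-aryloxy-5-ethoxyphenol rings of A5 (a Danheiser benzannulation in two directions).
- **In favour:** neither hindered diaryl ether is made by a coupling reaction. On this point the alternative is better than the chosen plan, which needs two copper-mediated arylations of hindered phenols. No metal is used, and the oxygen pattern of each new ring follows from the polarity of ketene and ynol ether.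
- **Against:** the hard part is untouched. The core with its dioxin and furan must still be built, and with exactly the A-1 and C-2 hydroxyls free. Those hindered hydroxyls must then be converted into aryl ethynyl ethers, which adds operations on the most valuable intermediate and creates hydrolytically and thermally delicate groups.
- **Comparison:**
  - Mechanism: both plans end in the six-electron closure of a dienylketene to a phenol and both rely on an ynol ether, so they are equal in kind.
  - Structure: the chosen benzannulation builds the ring that carries the regiochemical problem; the alternative builds the two symmetric outer rings, which can be bought.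
  - Step economy: worse, because every step to the core is still needed and the ethynylation is added.

**Alternative 3:** bromoquinone–resorcinol furan annulation.

- **Cut:** B-5–C-6 and the furan oxygen–C-1 bond. Ring B is 2-bromo-6-methoxy-1,4-benzoquinone A9; rings C and F are the symmetric resorcinol 2-(3,5-dimethoxyphenoxy)-5-methoxybenzene-1,3-diol A10.
- **Forward key step:** under acid a free ring carbon of A10 adds to A9 at the CH next to bromine; the resulting hydroquinone hydroxyl on B-4 condenses with the neighbouring resorcinol hydroxyl with loss of water, giving the dibenzofuran A8.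
- **In favour:** one step from two simple partners to the dibenzofuran, without palladium. Because A10 is symmetric, either free carbon and either hydroxyl give the same product. The chosen plan pays for differentiating the C-1 oxygen with a five-step fragment, a hindered Suzuki coupling and an oxidative C–H closure; here the alternative is clearly better. A8 carries a free hydroxyl on B-1 and bromine on B-6, the two handles for the dioxin.
- **Against:** the quinone offers several sites (CH next to bromine, CH next to methoxy, the bromine-bearing carbon, O- versus C-attack). Ring F of A10 is itself a nucleophilic phloroglucinol ether. Quinone–hydroquinone redox exchange can consume A9. Above all, ring A must afterwards be attached through two C–O bonds in the right orientation with four differentiated oxygens; this is the problem the chosen key step solves by construction, and it would bring back something like Alternative 1 (A3 is the silyl ether of A8).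
- **Comparison:**
  - Dibenzofuran half: the alternative is shorter and mechanistically simpler (better).
  - Dioxin and ring A half: it offers no solution of its own (worse).
  - Step economy: the total would be equal or lower only if the later attachment of ring A were as clean as the furan annulation.

Key step: step 7

## Route

Step 1
Reactants: 1 2,3-dihydroxy-4-methoxybenzaldehyde; 2 ethyl bromoacetate
Product: 4 ethyl 2-(3-formyl-2-hydroxy-6-methoxyphenoxy)acetate, via disodium dianion 3 (not isolated)
Conditions: NaH (2.1 equiv), DMSO, 20 °C; then 2 (1.0 equiv), 20 °C; aq. HCl work-up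
Reagents that add atoms: none
Why: In the dianion the B-1 oxygen is neither chelated to nor conjugated with the formyl group and is the more nucleophilic, so Williamson O-alkylation by the primary bromide should occur there and place the CH2 of the future dioxin on the B-1 oxygen.

Step 2
Reactants: 4 ethyl 2-(3-formyl-2-hydroxy-6-methoxyphenoxy)acetate
Product: 5 5-methoxy-2-oxo-2,3-dihydro-1,4-benzodioxine-8-carbaldehyde
Conditions: TsOH·H2O (5 mol%), toluene, reflux, ethanol removed (4 Å sieves in a Soxhlet thimble)
Reagents that add atoms: none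
Why: Acid-catalysed intramolecular transesterification (lactonisation) onto the B-6 hydroxyl closes the six-membered aryl lactone, driven by removal of ethanol; the carbonyl carbon thereby sits on the B-6 oxygen.

Step 3
Reactants: 5 5-methoxy-2-oxo-2,3-dihydro-1,4-benzodioxine-8-carbaldehyde
Product: 6 8-(1,3-dioxolan-2-yl)-5-methoxy-1,4-benzodioxin-2(3H)-one
Conditions: TMSOCH2CH2OTMS (1.5 equiv), TMSOTf (5 mol%), CH2Cl2, −78 to −20 °C; pyridine quench
Reagents that add atoms: 1,2-bis(trimethylsiloxy)ethane, C[Si](C)(C)OCCO[Si](C)(C)C
Why: Silyl-transfer acetalisation under aprotic conditions converts the aldehyde into the dioxolane without a free alcohol that could open the aryl lactone.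

Step 4
Reactants: 6 8-(1,3-dioxolan-2-yl)-5-methoxy-1,4-benzodioxin-2(3H)-one
Product: 7 8-(1,3-dioxolan-2-yl)-5-methoxy-1,4-benzodioxin-2-yl diphenyl phosphate
Conditions: (PhO)2P(O)Cl (1.5 equiv), KN(SiMe3)2 (1.2 equiv), THF/DMPU, −78 °C
Reagents that add atoms: diphenyl chlorophosphate, O=P(Cl)(Oc1ccccc1)Oc1ccccc1
Why: O-Phosphorylation of the lactone enolate in the presence of the electrophile gives the ketene acetal phosphate (lactone enol phosphate formation); trapping at −78 °C limits enolate fragmentation, and a ketene formed by loss of the tethered aryloxide can only re-close to the same enolate.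

Step 5
Reactants: 7 8-(1,3-dioxolan-2-yl)-5-methoxy-1,4-benzodioxin-2-yl diphenyl phosphate
Product: 8 [8-(1,3-dioxolan-2-yl)-5-methoxy-1,4-benzodioxin-2-yl]trimethylstannane
Conditions: Me3SnSnMe3 (1.2 equiv), Pd(PPh3)4 (5 mol%), LiCl (3 equiv), THF, 65 °C
Reagents that add atoms: hexamethylditin, C[Sn](C)(C)[Sn](C)(C)C
Why: Stille-type stannylation of an enol phosphate: oxidative addition of zerovalent palladium into the enol C–O bond, chloride-assisted transmetalation with the distannane and reductive elimination put tin on the carbon bound to the B-6 oxygen.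

Step 6
Reactants: 8 [8-(1,3-dioxolan-2-yl)-5-methoxy-1,4-benzodioxin-2-yl]trimethylstannane; 9 chromium hexacarbonyl
Product: 12 pentacarbonyl{[8-(1,3-dioxolan-2-yl)-5-methoxy-1,4-benzodioxin-2-yl](methoxy)methylidene}chromium, via vinyllithium 10 (not isolated), via lithium acylchromate 11 (not isolated)
Conditions: MeLi (1.0 equiv), THF, −78 °C; transfer onto Cr(CO)6, THF, −78 to 0 °C; Me3OBF4, CH2Cl2/H2O, 0 °C
Reagents that add atoms: trimethyloxonium tetrafluoroborate, C[O+](C)C.F[B-](F)(F)F
Why: Tin–lithium exchange gives the 2-lithio-1,4-benzodioxin, which adds to a carbonyl ligand of Cr(CO)6; O-methylation of the acylchromate with the Meerwein salt is the classical Fischer carbene synthesis and gives the complex of zerovalent chromium.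

Step 7
Reactants: 12 pentacarbonyl{[8-(1,3-dioxolan-2-yl)-5-methoxy-1,4-benzodioxin-2-yl](methoxy)methylidene}chromium; 13 ethoxyacetylene
Product: 15 6-(1,3-dioxolan-2-yl)-2-ethoxy-4,9-dimethoxydibenzo[b,e][1,4]dioxin-1-ol, via tricarbonylchromium arene complex 14 (not isolated)
Conditions: 13 (3 equiv, solution in hexanes), THF (0.05 M), 50 °C, sealed, argon; then air, Et2O, 20 °C
Reagents that add atoms: none
Why: Thermal loss of one CO from 12 opens a site for 13, which inserts into the Cr=C bond with its unsubstituted terminus on the former carbene carbon (A-4) and the ethoxy-bearing carbon on chromium; the steric rule for terminal alkynes and the polarisation of the ynol ether point the same way. CO insertion at the new chromium–carbon bond gives a chromium-bound dienylketene whose carbonyl carbon becomes A-1. Six-electron electrocyclisation of this ketene onto the dioxin CH carbon (A-6) closes ring A, and tautomerisation of the cyclohexadienone gives the phenol as its Cr(CO)3 complex 14, from which air releases 15. This is the Dötz benzannulation of an alkenyl(alkoxy)carbene complex, closest to the known cases with cyclic α-alkoxyalkenyl (dihydropyranyl and glycal-type) carbenes. No stereocentre is formed. The step needs regioselective insertion (secured by the terminal, donor-substituted alkyne), phenol formation in preference to non-carbonylative five-membered ring closure (favoured by chromium, an alkoxycarbene, an alkenyl substituent and a coordinating solvent) and the right orientation of ring A, which is fixed beforehand because the carbene carbon sits on the dioxin carbon attached to the B-6 oxygen. The three new oxygens emerge differentiated as methyl ether on A-4, ethyl ether on A-2 and free hydroxyl on A-1.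

Step 8
Reactants: 15 6-(1,3-dioxolan-2-yl)-2-ethoxy-4,9-dimethoxydibenzo[b,e][1,4]dioxin-1-ol; 16 1-iodo-3,5-dimethoxybenzene
Product: 18 1-(3,5-dimethoxyphenoxy)-2-ethoxy-4,9-dimethoxydibenzo[b,e][1,4]dioxine-6-carbaldehyde, via dioxolane-protected diaryl ether 17 (not isolated)
Conditions: 16 (1.5 equiv), CuI (10 mol%), picolinic acid (20 mol%), K3PO4, DMSO, 90 °C, argon; then 1 M HCl, THF, 20 °C
Reagents that add atoms: water, O
Why: Ullmann diaryl ether synthesis on the only free hydroxyl (A-1); the picolinate-ligated copper system is suited to phenols with two ortho substituents and the unhindered aryl iodide is a good partner; aqueous acid then hydrolyses the dioxolane.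

Step 9
Reactants: 18 1-(3,5-dimethoxyphenoxy)-2-ethoxy-4,9-dimethoxydibenzo[b,e][1,4]dioxine-6-carbaldehyde
Product: 20 1-(3,5-dimethoxyphenoxy)-2-ethoxy-4,9-dimethoxydibenzo[b,e][1,4]dioxin-6-ol, via aryl formate 19 (not isolated)
Conditions: mCPBA (1.3 equiv), NaHCO3, CH2Cl2, 0 to 20 °C; then K2CO3, MeOH, 20 °C
Reagents that add atoms: 3-chloroperbenzoic acid, OOC(=O)c1cccc(Cl)c1
Why: Dakin-type sequence: Baeyer–Villiger oxidation of the benzaldehyde, with aryl migration favoured by the ortho and para oxygen donors, gives the formate, and methanolysis frees the B-5 phenol.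

Step 10
Reactants: 20 1-(3,5-dimethoxyphenoxy)-2-ethoxy-4,9-dimethoxydibenzo[b,e][1,4]dioxin-6-ol
Product: 21 1-(3,5-dimethoxyphenoxy)-2-ethoxy-4,9-dimethoxydibenzo[b,e][1,4]dioxin-6-yl trifluoromethanesulfonate
Conditions: Tf2O, pyridine, CH2Cl2, 0 °C
Reagents that add atoms: trifluoromethanesulfonic anhydride, O=S(=O)(OS(=O)(=O)C(F)(F)F)C(F)(F)F
Why: O-Sulfonylation of the single free phenol gives the aryl triflate, the electrophile for cross-coupling at B-5.

Step 11
Reactants: 22 2-hydroxy-4,6-dimethoxybenzaldehyde
Product: 23 3-bromo-2-hydroxy-4,6-dimethoxybenzaldehyde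
Conditions: NBS (1.0 equiv), MeCN, 0 to 20 °C
Reagents that add atoms: N-bromosuccinimide, O=C1CCC(=O)N1Br
Why: Electrophilic aromatic bromination; the hydrogen-bonded hydroxyl directs the electrophile to the position between OH and OMe (para to the 6-methoxy group), as is usual for 2-hydroxy-4,6-dialkoxyaryl carbonyl compounds, and this carbon is the future C-6.

Step 12
Reactants: 23 3-bromo-2-hydroxy-4,6-dimethoxybenzaldehyde
Product: 24 3-bromo-4,6-dimethoxy-2-(methoxymethoxy)benzaldehyde
Conditions: NaH, MOMCl, DMF, 0 to 20 °C
Reagents that add atoms: chloromethyl methyl ether, COCCl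
Why: Williamson-type protection of the chelated phenol as its methoxymethyl (MOM) ether marks the future furan oxygen (C-1) with a group that can be removed without touching methyl ethers.

Step 13
Reactants: 24 3-bromo-4,6-dimethoxy-2-(methoxymethoxy)benzaldehyde
Product: 26 3-bromo-4,6-dimethoxy-2-(methoxymethoxy)phenol, via aryl formate 25 (not isolated)
Conditions: mCPBA, NaHCO3, CH2Cl2, 0 to 20 °C; then K2CO3, MeOH, 20 °C
Reagents that add atoms: 3-chloroperbenzoic acid, OOC(=O)c1cccc(Cl)c1
Why: Baeyer–Villiger oxidation of a 2,4,6-trioxygenated benzaldehyde and formate methanolysis (Dakin-type) turn the formyl carbon into the C-2 hydroxyl; the buffer protects the MOM ether.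

Step 14
Reactants: 26 3-bromo-4,6-dimethoxy-2-(methoxymethoxy)phenol; 16 1-iodo-3,5-dimethoxybenzene
Product: 27 2-bromo-4-(3,5-dimethoxyphenoxy)-1,5-dimethoxy-3-(methoxymethoxy)benzene
Conditions: 16 (1.3 equiv), CuI (10 mol%), picolinic acid (20 mol%), K3PO4, DMSO, 80 °C, argon
Reagents that add atoms: none
Why: Ullmann diaryl ether synthesis attaches ring F; the substrate's own C–Br bond, flanked by two alkoxy groups, should be far less reactive toward copper than the unhindered aryl iodide.

Step 15
Reactants: 27 2-bromo-4-(3,5-dimethoxyphenoxy)-1,5-dimethoxy-3-(methoxymethoxy)benzene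
Product: 29 2-[3-(3,5-dimethoxyphenoxy)-4,6-dimethoxy-2-(methoxymethoxy)phenyl]-4,4,5,5-tetramethyl-1,3,2-dioxaborolane, via aryllithium 28 (not isolated)
Conditions: n-BuLi (1.05 equiv), THF, −78 °C; i-PrOBpin, −78 to 20 °C; aq. NH4Cl
Reagents that add atoms: 2-isopropoxy-4,4,5,5-tetramethyl-1,3,2-dioxaborolane, CC(C)OB1OC(C)(C)C(C)(C)O1
Why: Bromine–lithium exchange at −78 °C is faster than any directed deprotonation, so the metal sits only at C-6; borylation gives the pinacol boronate, which resists protodeboronation better than the free 2,6-dialkoxyarylboronic acid.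

Step 16
Reactants: 21 1-(3,5-dimethoxyphenoxy)-2-ethoxy-4,9-dimethoxydibenzo[b,e][1,4]dioxin-6-yl trifluoromethanesulfonate; 29 2-[3-(3,5-dimethoxyphenoxy)-4,6-dimethoxy-2-(methoxymethoxy)phenyl]-4,4,5,5-tetramethyl-1,3,2-dioxaborolane
Product: 31 2-[1-(3,5-dimethoxyphenoxy)-2-ethoxy-4,9-dimethoxydibenzo[b,e][1,4]dioxin-6-yl]-6-(3,5-dimethoxyphenoxy)-3,5-dimethoxyphenol, via MOM-protected biaryl 30 (not isolated)
Conditions: Pd(OAc)2 (5 mol%), SPhos (10 mol%), K3PO4, toluene/H2O, 100 °C; then HCl, MeOH/THF, 50 °C
Reagents that add atoms: none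
Why: Suzuki–Miyaura coupling forms the tri-ortho-substituted B-5–C-6 bond, SPhos being a ligand suited to 2,6-dialkoxyaryl boron reagents and aryl triflates; acid methanolysis then removes only the MOM group and frees the C-1 hydroxyl.

Step 17
Reactants: 31 2-[1-(3,5-dimethoxyphenoxy)-2-ethoxy-4,9-dimethoxydibenzo[b,e][1,4]dioxin-6-yl]-6-(3,5-dimethoxyphenoxy)-3,5-dimethoxyphenol
Product: 32 nona-O-alkyl phlorofucofuroeckol A (ethyl on the A-2 oxygen; methyl on the other eight)
Conditions: Pd(OAc)2 (10 mol%), 3-nitropyridine (10 mol%), PhCO3t-Bu (2 equiv), C6F6/1,3-dimethyl-2-imidazolidinone, 90 °C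
Reagents that add atoms: none
Why: Phenol-directed C–H activation/C–O cyclisation of a 2-arylphenol to a dibenzofuran under divalent palladium catalysis: the palladium phenoxide palladates B-4, the only free position ortho to the biaryl bond on ring B, through a six-membered palladacycle, and oxidant-induced C–O reductive elimination closes the furan.

Step 18
Reactants: 32 nona-O-alkyl phlorofucofuroeckol A (ethyl on the A-2 oxygen; methyl on the other eight)
Product: 33 phlorofucofuroeckol A
Conditions: BBr3 (excess), CH2Cl2, −78 to 20 °C; then MeOH, H2O, under argon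
Reagents that add atoms: none
Why: Lewis acid-mediated cleavage of aryl alkyl ethers removes eight methyl groups and one ethyl group, while diaryl ether, dioxin and furan C–O bonds are inert to BBr3; the step is placed last and worked up without base or air because the nona-phenol is oxidation-sensitive.

## Compound list

1 | 2,3-dihydroxy-4-methoxybenzaldehyde | COc1ccc(C=O)c(O)c1O | starting material
2 | ethyl bromoacetate | CCOC(=O)CBr | starting material
3 | disodium 3-formyl-6-methoxybenzene-1,2-diolate (dianion of 1) | [Na+].[Na+].COc1ccc(C=O)c([O-])c1[O-] | intermediate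
4 | ethyl 2-(3-formyl-2-hydroxy-6-methoxyphenoxy)acetate | CCOC(=O)COc1c(OC)ccc(C=O)c1O | intermediate
5 | 5-methoxy-2-oxo-2,3-dihydro-1,4-benzodioxine-8-carbaldehyde | COc1ccc(C=O)c2OC(=O)COc12 | intermediate
6 | 8-(1,3-dioxolan-2-yl)-5-methoxy-1,4-benzodioxin-2(3H)-one | COc1ccc(C2OCCO2)c2OC(=O)COc12 | intermediate
7 | 8-(1,3-dioxolan-2-yl)-5-methoxy-1,4-benzodioxin-2-yl diphenyl phosphate | COc1ccc(C2OCCO2)c2OC(OP(=O)(Oc3ccccc3)Oc3ccccc3)=COc12 | intermediate
8 | [8-(1,3-dioxolan-2-yl)-5-methoxy-1,4-benzodioxin-2-yl]trimethylstannane | COc1ccc(C2OCCO2)c2OC([Sn](C)(C)C)=COc12 | intermediate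
9 | chromium hexacarbonyl | O=C=[Cr](=C=O)(=C=O)(=C=O)(=C=O)=C=O | starting material
10 | [8-(1,3-dioxolan-2-yl)-5-methoxy-1,4-benzodioxin-2-yl]lithium | COc1ccc(C2OCCO2)c2OC([Li])=COc12 | intermediate
11 | lithium pentacarbonyl{[8-(1,3-dioxolan-2-yl)-5-methoxy-1,4-benzodioxin-2-yl]carbonyl}chromate | [Li+].COc1ccc(C2OCCO2)c2OC(C([O-])=[Cr](=C=O)(=C=O)(=C=O)(=C=O)=C=O)=COc12 | intermediate
12 | pentacarbonyl{[8-(1,3-dioxolan-2-yl)-5-methoxy-1,4-benzodioxin-2-yl](methoxy)methylidene}chromium | COC(=[Cr](=C=O)(=C=O)(=C=O)(=C=O)=C=O)C1=COc2c(OC)ccc(C3OCCO3)c2O1 | intermediate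
13 | ethoxyacetylene | CCOC#C | starting material
14 | tricarbonylchromium complex of 15, metal η6-bound to ring A (written as two components) | COc1cc(OCC)c(O)c2Oc3c(OC)ccc(C4OCCO4)c3Oc12.O=C=[Cr](=C=O)=C=O | intermediate
15 | 6-(1,3-dioxolan-2-yl)-2-ethoxy-4,9-dimethoxydibenzo[b,e][1,4]dioxin-1-ol | COc1cc(OCC)c(O)c2Oc3c(OC)ccc(C4OCCO4)c3Oc12 | intermediate
16 | 1-iodo-3,5-dimethoxybenzene | COc1cc(I)cc(OC)c1 | starting material
17 | 1-(3,5-dimethoxyphenoxy)-6-(1,3-dioxolan-2-yl)-2-ethoxy-4,9-dimethoxydibenzo[b,e][1,4]dioxin | COc1cc(OCC)c(Oc4cc(OC)cc(OC)c4)c2Oc3c(OC)ccc(C5OCCO5)c3Oc12 | intermediate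
18 | 1-(3,5-dimethoxyphenoxy)-2-ethoxy-4,9-dimethoxydibenzo[b,e][1,4]dioxine-6-carbaldehyde | COc1cc(OCC)c(Oc4cc(OC)cc(OC)c4)c2Oc3c(OC)ccc(C=O)c3Oc12 | intermediate
19 | 1-(3,5-dimethoxyphenoxy)-2-ethoxy-4,9-dimethoxydibenzo[b,e][1,4]dioxin-6-yl formate | COc1cc(OCC)c(Oc4cc(OC)cc(OC)c4)c2Oc3c(OC)ccc(OC=O)c3Oc12 | intermediate
20 | 1-(3,5-dimethoxyphenoxy)-2-ethoxy-4,9-dimethoxydibenzo[b,e][1,4]dioxin-6-ol | COc1cc(OCC)c(Oc4cc(OC)cc(OC)c4)c2Oc3c(OC)ccc(O)c3Oc12 | intermediate
21 | 1-(3,5-dimethoxyphenoxy)-2-ethoxy-4,9-dimethoxydibenzo[b,e][1,4]dioxin-6-yl trifluoromethanesulfonate | COc1cc(OCC)c(Oc4cc(OC)cc(OC)c4)c2Oc3c(OC)ccc(OS(=O)(=O)C(F)(F)F)c3Oc12 | intermediate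
22 | 2-hydroxy-4,6-dimethoxybenzaldehyde | COc1cc(O)c(C=O)c(OC)c1 | starting material
23 | 3-bromo-2-hydroxy-4,6-dimethoxybenzaldehyde | COc1cc(OC)c(C=O)c(O)c1Br | intermediate
24 | 3-bromo-4,6-dimethoxy-2-(methoxymethoxy)benzaldehyde | COCOc1c(Br)c(OC)cc(OC)c1C=O | intermediate
25 | 3-bromo-4,6-dimethoxy-2-(methoxymethoxy)phenyl formate | COCOc1c(Br)c(OC)cc(OC)c1OC=O | intermediate
26 | 3-bromo-4,6-dimethoxy-2-(methoxymethoxy)phenol | COCOc1c(Br)c(OC)cc(OC)c1O | intermediate
27 | 2-bromo-4-(3,5-dimethoxyphenoxy)-1,5-dimethoxy-3-(methoxymethoxy)benzene | COCOc1c(Br)c(OC)cc(OC)c1Oc2cc(OC)cc(OC)c2 | intermediate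
28 | [3-(3,5-dimethoxyphenoxy)-4,6-dimethoxy-2-(methoxymethoxy)phenyl]lithium | COCOc1c([Li])c(OC)cc(OC)c1Oc2cc(OC)cc(OC)c2 | intermediate
29 | 2-[3-(3,5-dimethoxyphenoxy)-4,6-dimethoxy-2-(methoxymethoxy)phenyl]-4,4,5,5-tetramethyl-1,3,2-dioxaborolane | COCOc1c(B2OC(C)(C)C(C)(C)O2)c(OC)cc(OC)c1Oc3cc(OC)cc(OC)c3 | intermediate
30 | 1-(3,5-dimethoxyphenoxy)-6-[3-(3,5-dimethoxyphenoxy)-4,6-dimethoxy-2-(methoxymethoxy)phenyl]-2-ethoxy-4,9-dimethoxydibenzo[b,e][1,4]dioxin | COc1cc(OCC)c(Oc4cc(OC)cc(OC)c4)c2Oc3c(OC)ccc(-c5c(OCOC)c(Oc6cc(OC)cc(OC)c6)c(OC)cc5OC)c3Oc12 | intermediate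
31 | 2-[1-(3,5-dimethoxyphenoxy)-2-ethoxy-4,9-dimethoxydibenzo[b,e][1,4]dioxin-6-yl]-6-(3,5-dimethoxyphenoxy)-3,5-dimethoxyphenol | COc1cc(OCC)c(Oc4cc(OC)cc(OC)c4)c2Oc3c(OC)ccc(-c5c(O)c(Oc6cc(OC)cc(OC)c6)c(OC)cc5OC)c3Oc12 | intermediate
32 | nona-O-alkyl phlorofucofuroeckol A (ethyl on the A-2 oxygen; methyl on the other eight) | COc1cc(OCC)c(Oc4cc(OC)cc(OC)c4)c2Oc3c(OC)cc5oc6c(Oc7cc(OC)cc(OC)c7)c(OC)cc(OC)c6c5c3Oc12 | intermediate
33 | phlorofucofuroeckol A | Oc1cc(O)cc(Oc2c(O)cc(O)c3c2Oc2c(O)cc4oc5c(Oc6cc(O)cc(O)c6)c(O)cc(O)c5c4c2O3)c1 | target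

## Step count and least certain steps

Total: 18 steps. Longest linear sequence: 13 steps (steps 1–10 and 16–18). The ring C–F branch (steps 11–15) has 5 steps and joins at step 16.

**Step 7 (key step).** The reaction may stop after alkyne insertion, because the ethoxy group stabilises the new dienylcarbene, or it may drift to non-carbonylative products or to oligomerisation of the ynol ether on the metal. Fallback from 12 (with 13), back at 15: the two events are separated. At or below 20 °C in a non-coordinating solvent 13 should insert into the Cr=C bond to give the insertion product pentacarbonyl{1-ethoxy-3-methoxy-3-[8-(1,3-dioxolan-2-yl)-5-methoxy-1,4-benzodioxin-2-yl]prop-2-en-1-ylidene}chromium F1 (double-bond geometry not fixed; the isomers interconvert on irradiation). F1 would then be irradiated with visible light in THF under CO; photochemical CO insertion at the carbene carbon gives the same dienylketene, which cyclises to 15.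

**Step 6.** The 2-lithio-1,4-benzodioxin 10 may fragment by β-elimination of the aryloxide before it is captured, since Cr(CO)6 reacts only as the mixture warms. Fallback from 7, back at 12, without an alkenyllithium:

- palladium-catalysed methoxycarbonylation of 7 (Pd(OAc)2, 1,3-bis(diphenylphosphino)propane, CO, MeOH, Et3N) to methyl 8-(1,3-dioxolan-2-yl)-5-methoxy-1,4-benzodioxine-2-carboxylate F2;
- saponification (LiOH) to 8-(1,3-dioxolan-2-yl)-5-methoxy-1,4-benzodioxine-2-carboxylic acid F3;
- neutral chlorination with 1-chloro-N,N,2-trimethylprop-1-en-1-amine to 8-(1,3-dioxolan-2-yl)-5-methoxy-1,4-benzodioxine-2-carbonyl chloride F4;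
- acylation of K2Cr(CO)5 (from Cr(CO)6 and KC8) to potassium pentacarbonyl{[8-(1,3-dioxolan-2-yl)-5-methoxy-1,4-benzodioxin-2-yl]carbonyl}chromate F5;
- O-methylation with Me3OBF4 to 12.

**Step 16.** Protodeboronation of the 2,6-dialkoxyaryl boronate may outrun transmetalation at the congested biaryl axis, and the triflate may hydrolyse. Fallback from 27 and 21, back at 30: 27 is lithiated to 28 as in step 15 and transmetalated with ZnCl2 to [3-(3,5-dimethoxyphenoxy)-4,6-dimethoxy-2-(methoxymethoxy)phenyl]zinc chloride F6. Negishi coupling of F6 with 21 (Pd2(dba)3, RuPhos, THF, 65 °C) would give 30 without a protolytically labile boron species.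

**Step 17.** The free, tetra-oxygenated phenol may be degraded by the oxidant, the phloroglucinol-type rings E and F may be palladated, or the crowded phenoxide may fail to bind palladium. Fallback from 18 (and 27), back at 32: the furan oxygen is put on B-4 first and the biaryl bond is closed last, without an oxidant in the ring-closing step.

- Iridium-catalysed ortho-borylation of 18 through its tert-butylimine formed in the flask ([Ir(cod)OMe]2, 8-aminoquinoline, B2pin2, t-BuNH2; hydrolytic work-up) gives 1-(3,5-dimethoxyphenoxy)-2-ethoxy-4,9-dimethoxy-7-(4,4,5,5-tetramethyl-1,3,2-dioxaborolan-2-yl)dibenzo[b,e][1,4]dioxine-6-carbaldehyde F7. B-4 is the only C–H ortho to the formyl group.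
- Acid methanolysis of 27 gives 2-bromo-6-(3,5-dimethoxyphenoxy)-3,5-dimethoxyphenol F8.
- Chan–Lam coupling of F7 with F8 (Cu(OAc)2, pyridine, B(OH)3, MeCN, air) gives 7-[2-bromo-6-(3,5-dimethoxyphenoxy)-3,5-dimethoxyphenoxy]-1-(3,5-dimethoxyphenoxy)-2-ethoxy-4,9-dimethoxydibenzo[b,e][1,4]dioxine-6-carbaldehyde F9.
- Dakin oxidation as in step 9 gives 7-[2-bromo-6-(3,5-dimethoxyphenoxy)-3,5-dimethoxyphenoxy]-1-(3,5-dimethoxyphenoxy)-2-ethoxy-4,9-dimethoxydibenzo[b,e][1,4]dioxin-6-ol F10.
- Triflation as in step 10 gives 7-[2-bromo-6-(3,5-dimethoxyphenoxy)-3,5-dimethoxyphenoxy]-1-(3,5-dimethoxyphenoxy)-2-ethoxy-4,9-dimethoxydibenzo[b,e][1,4]dioxin-6-yl trifluoromethanesulfonate F11.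
- Ditin-mediated intramolecular biaryl coupling of the triflate and the bromide (Stille–Kelly; Me3SnSnMe3, Pd(PPh3)4, LiCl, dioxane, 100 °C) joins B-5 to C-6 and gives 32.

## Further compounds

F1 | step 7 | pentacarbonyl{1-ethoxy-3-methoxy-3-[8-(1,3-dioxolan-2-yl)-5-methoxy-1,4-benzodioxin-2-yl]prop-2-en-1-ylidene}chromium | CCOC(=[Cr](=C=O)(=C=O)(=C=O)(=C=O)=C=O)C=C(OC)C1=COc2c(OC)ccc(C3OCCO3)c2O1
F2 | step 6 | methyl 8-(1,3-dioxolan-2-yl)-5-methoxy-1,4-benzodioxine-2-carboxylate | COC(=O)C1=COc2c(OC)ccc(C3OCCO3)c2O1
F3 | step 6 | 8-(1,3-dioxolan-2-yl)-5-methoxy-1,4-benzodioxine-2-carboxylic acid | OC(=O)C1=COc2c(OC)ccc(C3OCCO3)c2O1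
F4 | step 6 | 8-(1,3-dioxolan-2-yl)-5-methoxy-1,4-benzodioxine-2-carbonyl chloride | ClC(=O)C1=COc2c(OC)ccc(C3OCCO3)c2O1
F5 | step 6 | potassium pentacarbonyl{[8-(1,3-dioxolan-2-yl)-5-methoxy-1,4-benzodioxin-2-yl]carbonyl}chromate | [K+].COc1ccc(C2OCCO2)c2OC(C([O-])=[Cr](=C=O)(=C=O)(=C=O)(=C=O)=C=O)=COc12
F6 | step 16 | [3-(3,5-dimethoxyphenoxy)-4,6-dimethoxy-2-(methoxymethoxy)phenyl]zinc chloride | COCOc1c([Zn]Cl)c(OC)cc(OC)c1Oc2cc(OC)cc(OC)c2
F7 | step 17 | 1-(3,5-dimethoxyphenoxy)-2-ethoxy-4,9-dimethoxy-7-(4,4,5,5-tetramethyl-1,3,2-dioxaborolan-2-yl)dibenzo[b,e][1,4]dioxine-6-carbaldehyde | COc1cc(OCC)c(Oc4cc(OC)cc(OC)c4)c2Oc3c(OC)cc(B5OC(C)(C)C(C)(C)O5)c(C=O)c3Oc12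
F8 | step 17 | 2-bromo-6-(3,5-dimethoxyphenoxy)-3,5-dimethoxyphenol | COc1cc(OC)c(Oc2cc(OC)cc(OC)c2)c(O)c1Br
F9 | step 17 | 7-[2-bromo-6-(3,5-dimethoxyphenoxy)-3,5-dimethoxyphenoxy]-1-(3,5-dimethoxyphenoxy)-2-ethoxy-4,9-dimethoxydibenzo[b,e][1,4]dioxine-6-carbaldehyde | COc1cc(OCC)c(Oc4cc(OC)cc(OC)c4)c2Oc3c(OC)cc(Oc5c(Br)c(OC)cc(OC)c5Oc6cc(OC)cc(OC)c6)c(C=O)c3Oc12
F10 | step 17 | 7-[2-bromo-6-(3,5-dimethoxyphenoxy)-3,5-dimethoxyphenoxy]-1-(3,5-dimethoxyphenoxy)-2-ethoxy-4,9-dimethoxydibenzo[b,e][1,4]dioxin-6-ol | COc1cc(OCC)c(Oc4cc(OC)cc(OC)c4)c2Oc3c(OC)cc(Oc5c(Br)c(OC)cc(OC)c5Oc6cc(OC)cc(OC)c6)c(O)c3Oc12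
F11 | step 17 | 7-[2-bromo-6-(3,5-dimethoxyphenoxy)-3,5-dimethoxyphenoxy]-1-(3,5-dimethoxyphenoxy)-2-ethoxy-4,9-dimethoxydibenzo[b,e][1,4]dioxin-6-yl trifluoromethanesulfonate | COc1cc(OCC)c(Oc4cc(OC)cc(OC)c4)c2Oc3c(OC)cc(Oc5c(Br)c(OC)cc(OC)c5Oc6cc(OC)cc(OC)c6)c(OS(=O)(=O)C(F)(F)F)c3Oc12
A1 | alternative 1 | 2-(3,5-dimethoxyphenoxy)-3-(dibenzofuranyloxy)-5-methoxy-1,4-benzoquinone (dibenzofuran unit as in A3, bound through its B-1 oxygen) | COC1=CC(=O)C(Oc2cc(OC)cc(OC)c2)=C(Oc2c(OC)cc3oc4c(Oc5cc(OC)cc(OC)c5)c(O[Si](C(C)C)(C(C)C)C(C)C)cc(OC)c4c3c2Br)C1=O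
A2 | alternative 1 | 2,3-dichloro-5-methoxy-1,4-benzoquinone | COC1=CC(=O)C(Cl)=C(Cl)C1=O
A3 | alternative 1 | dibenzofuran bromophenol of rings B, C and F (B-1 OH, B-2 OMe, B-6 Br, C-2 3,5-dimethoxyphenoxy, C-3 triisopropylsilyloxy, C-5 OMe) | COc1cc2oc3c(Oc4cc(OC)cc(OC)c4)c(O[Si](C(C)C)(C(C)C)C(C)C)cc(OC)c3c2c(Br)c1O
A4 | alternative 1 | 3,5-dimethoxyphenol | COc1cc(O)cc(OC)c1
A5 | alternative 2 | target as its penta-O-methyl di-O-ethyl ether with one free hydroxyl on each of rings E and F | CCOc1cc(O)cc(Oc2c(OC)cc(OC)c3c2Oc2c(OC)cc4oc5c(Oc6cc(O)cc(OCC)c6)c(OC)cc(OC)c5c4c2O3)c1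
A6 | alternative 2 | penta-O-methyl core bearing ethynyl ethers on the A-1 and C-2 oxygens | C#COc1c(OC)cc(OC)c2c1Oc1c(OC)cc3oc4c(OC#C)c(OC)cc(OC)c4c3c1O2
A7 | alternative 2 | 3-ethoxycyclobut-2-en-1-one | CCOC1=CC(=O)C1
A8 | alternative 3 | dibenzofuran of rings B, C and F with free hydroxyls on B-1 and C-3 and bromine on B-6 | COc1cc2oc3c(Oc4cc(OC)cc(OC)c4)c(O)cc(OC)c3c2c(Br)c1O
A9 | alternative 3 | 2-bromo-6-methoxy-1,4-benzoquinone | COC1=CC(=O)C=C(Br)C1=O
A10 | alternative 3 | 2-(3,5-dimethoxyphenoxy)-5-methoxybenzene-1,3-diol | COc1cc(O)c(Oc2cc(OC)cc(OC)c2)c(O)c1
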